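## Retrosynthetic overview

1. Target 20 is cut at its two ring A C–O bonds, the ester bond O3–C(=O) and the C18–OH bond; both come from one oxasilolane 13 (O3–SiEt2–C18), opened by angeloyl fluoride 16 and then oxidised at C18–Si.
2. 13 comes from hydroxyl-directed C–H silylation of the equatorial C4 methyl of the 3-ol 10, with the side-chain (Z)-enediol masked as a dioxepine acetonide.
3. 10 goes back through triol 8 to butenolide tosylate 6: lactone to (Z)-2-ene-1,4-diol, and C19–OTs to C19H3.
4. 6 comes from andrographolide 1 by 19-O-tosylation, acetylation and SN2′ hydride loss of the 14-acetate.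
5. No carbocycle is built: rings A and B with C3, C5, C9 and C10 come intact from 1. Only two temporary heterocycles are formed, the dioxepine first (step 4) and the oxasilolane second (step 5).

Assumption: ent-labdane numbering is used, with α meaning the face of the C10 methyl (C20); C19 is the axial 4α carbon, C18 the equatorial 4β carbon, and H5 and H9 are β. On this reading the target is (3R,4S,5S,9R,10S,13Z), an ent-labda-8(17),13-diene-3α,15,16,18-tetraol 3-angelate.

## Route

Step 1
Reactants: 1 andrographolide; 2 4-toluenesulfonyl chloride; 3 acetic anhydride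
Product: 5 3,14-di-O-acetyl-19-O-tosylandrographolide, via 19-tosylate 4 (not isolated)
Conditions: 2 (1.15 equiv), pyridine, 0 °C, 24 h; then 3 (6 equiv), DMAP (10 mol %), 0 → 23 °C
Reagents that add atoms: 4-toluenesulfonyl chloride Cc1ccc(cc1)S(Cl)(=O)=O; acetic anhydride CC(=O)OC(C)=O
Why: Selective O-sulfonylation followed by DMAP-catalysed acetylation: TsCl in cold pyridine takes the only primary hydroxyl (C19) ahead of the secondary allylic 14-OH and the hindered 3-OH, and excess Ac2O then caps O3 and turns O14 into the allylic leaving group needed next; no stereocentre is touched.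

Step 2
Reactants: 5 3,14-di-O-acetyl-19-O-tosylandrographolide
Product: 6 3-O-acetyl-19-O-tosyl-14-deoxyandrographolide
Conditions: NaBH4 (1.5 equiv), THF/MeOH 5:1, −10 → 0 °C
Reagents that add atoms: none
Why: SN2′ (conjugate addition–elimination) reduction of a Baylis–Hillman-type allylic acetate: hydride adds to C12 of the alkylidene lactone and the enolate expels the 14-acetate, which moves the alkene to C13=C14 inside the ring (so it can only be Z later) and removes the C14 stereocentre, while NaBH4 at 0 °C leaves the lactone carbonyl, the 3-acetate and the neopentyl tosylate alone.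

Step 3
Reactants: 6 3-O-acetyl-19-O-tosyl-14-deoxyandrographolide
Product: 8 ent-labda-8(17),13Z-diene-3α,15,16-triol, via tosyl triol 7 (not isolated)
Conditions: i-Bu2AlH (6 equiv), CH2Cl2, −78 → 0 °C; then LiEt3BH (8 equiv), THF, 0 → 65 °C; aq. KNaC4H4O6 work-up
Reagents that add atoms: none
Why: Two hydride reductions in one flask: i-Bu2AlH gives clean 1,2-reduction of the butenolide to the (Z)-2-ene-1,4-diol (geometry fixed by the ring) and cleaves the 3-acetate, then LiEt3BH, the most nucleophilic simple hydride, displaces the neopentyl primary tosylate (SN2) so that C19 becomes the axial methyl and C4 a gem-dimethyl carbon.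

Step 4
Reactants: 8 ent-labda-8(17),13Z-diene-3α,15,16-triol; 9 2,2-dimethoxypropane
Product: 10 15,16-O-isopropylidene-ent-labda-8(17),13-diene-3α,15,16-triol
Conditions: 9 (3 equiv), PPTS (5 mol %), CH2Cl2, 23 °C
Reagents that add atoms: 2,2-dimethoxypropane COC(C)(C)OC
Why: Acid-catalysed acetal exchange in which only the cis-2-ene-1,4-diol can close a ring (a 4,7-dihydro-1,3-dioxepine), leaving the hindered 3-OH free as the directing group.

Step 5
Reactants: 10 15,16-O-isopropylidene-ent-labda-8(17),13-diene-3α,15,16-triol; 11 diethylsilane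
Product: 13 3α-O,18-C-(diethylsilanediyl) oxasilolane of 10, via hydrosilyl ether 12 (not isolated)
Conditions: 11 (1.5 equiv), [Ir(cod)OMe]2 (0.5 mol %), THF, 23 °C; evaporate; then [Ir(cod)OMe]2 (2 mol %), 3,4,7,8-tetramethyl-1,10-phenanthroline (5 mol %), norbornene (1.2 equiv), THF, 100 °C
Reagents that add atoms: diethylsilane CC[SiH2]CC
Why: Hydroxyl-directed iridium-catalysed C–H silylation (Hartwig type): dehydrogenative O-silylation gives the Si–H ether, whose iridium silyl complex cleaves a γ primary C–H bond and closes the five-membered oxasilolane on the equatorial 4β-methyl (C18) and not on the axial 4α-methyl that clashes with C20, which sets C4 in the target configuration; norbornene takes up the hydrogen and the hindered alkenes of 10 should be left alone.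

Step 6
Reactants: 14 angelic acid; 15 cyanuric fluoride
Product: 16 angeloyl fluoride
Conditions: 15, pyridine (1 equiv), CH2Cl2, −10 → 0 °C; cold aqueous wash, used as a dried CH2Cl2 solution
Reagents that add atoms: cyanuric fluoride Fc1nc(F)nc(F)n1
Why: Deoxyfluorination of a carboxylic acid with cyanuric fluoride; the cold, chloride-free conditions give the small, fairly stable acyl fluoride without Z to E isomerisation.

Step 7
Reactants: 13 3α-O,18-C-(diethylsilanediyl) oxasilolane of 10; 16 angeloyl fluoride; 17 hydrogen peroxide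
Product: 19 3-O-angeloyl-15,16-O-isopropylidene-ent-labda-8(17),13-diene-3α,15,16,18-tetraol, via fluorosilane 18 (not isolated)
Conditions: 16 (1.3 equiv), [Bu4N][Ph3SiF2] (5 mol %), THF, 0 → 23 °C; MeOH quench; then KF, KHCO3, 30% aq. 17, THF/MeOH, 23 °C
Reagents that add atoms: angeloyl fluoride C/C=C(/C)C(F)=O; hydrogen peroxide OO
Why: Proposed new method: fluoride-catalysed acylative opening of a 1,2-oxasilolane by an acyl fluoride, followed in the same flask by Tamao–Fleming oxidation: fluoride adds to the strained, Lewis-acidic ring silicon, the pentacoordinate siliconate hands its alkoxide oxygen O3 to the small acyl fluoride and the fluoride set free carries the chain (net Si–O + F–C(=O) → Si–F + O–C(=O), driven by the Si–F bond), so the angelate can only land on O3 while C18 is kept as a fluorosilane that H2O2/KF then converts with retention into C18–OH; the closest known reactions are the fluoride-catalysed acylation of silyl ethers with acyl fluorides (the carbonyl counterpart of sulfur–fluoride exchange), the cleavage of simple oxasilacyclopentanes by acyl halides, and the Tamao–Fleming oxidation of fluorosilanes.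

Step 8
Reactants: 19 3-O-angeloyl-15,16-O-isopropylidene-ent-labda-8(17),13-diene-3α,15,16,18-tetraol
Product: 20 ent-labda-8(17),13Z-diene-3α,15,16,18-tetraol 3-angelate (CNP0237954.1)
Conditions: PPTS (10 mol %), MeOH, 0 → 23 °C
Reagents that add atoms: none
Why: Acid-catalysed transacetalisation of the labile seven-membered acetonide in methanol; the medium is non-basic, so the angelate neither migrates to O18 nor isomerises, and no stereocentre is affected.

## Compound list

1 | andrographolide (ent-labdane: 3α-OH, axial 4α-CH2OH = C19, 14S-OH, 8(17)-ene, 12E-ene, 16,15-olide) | C=C1CC[C@H]2[C@@](C)(CC[C@@H](O)[C@]2(CO)C)[C@@H]1C/C=C1/C(=O)OC[C@H]1O | starting material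
2 | 4-toluenesulfonyl chloride | Cc1ccc(cc1)S(Cl)(=O)=O | starting material
3 | acetic anhydride | CC(=O)OC(C)=O | starting material
4 | 19-O-tosylandrographolide | C=C1CC[C@H]2[C@@](C)(CC[C@@H](O)[C@]2(COS(=O)(=O)c3ccc(C)cc3)C)[C@@H]1C/C=C1/C(=O)OC[C@H]1O | intermediate
5 | 3,14-di-O-acetyl-19-O-tosylandrographolide | C=C1CC[C@H]2[C@@](C)(CC[C@@H](OC(C)=O)[C@]2(COS(=O)(=O)c3ccc(C)cc3)C)[C@@H]1C/C=C1/C(=O)OC[C@H]1OC(C)=O | intermediate
6 | 3-O-acetyl-19-O-tosyl-14-deoxyandrographolide (3α-acetoxy-19-tosyloxy-ent-labda-8(17),13-dien-16,15-olide) | C=C1CC[C@H]2[C@@](C)(CC[C@@H](OC(C)=O)[C@]2(COS(=O)(=O)c3ccc(C)cc3)C)[C@@H]1CCC1=CCOC1=O | intermediate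
7 | 19-O-tosyl-ent-labda-8(17),13Z-diene-3α,15,16,19-tetraol | C=C1CC[C@H]2[C@@](C)(CC[C@@H](O)[C@]2(COS(=O)(=O)c3ccc(C)cc3)C)[C@@H]1CC/C(=C/CO)CO | intermediate
8 | ent-labda-8(17),13Z-diene-3α,15,16-triol, (Z)-2-{2-[(1R,4aS,6R,8aS)-6-hydroxy-5,5,8a-trimethyl-2-methylidenedecahydronaphthalen-1-yl]ethyl}but-2-ene-1,4-diol | C=C1CC[C@H]2[C@@](C)(CC[C@@H](O)C2(C)C)[C@@H]1CC/C(=C/CO)CO | intermediate
9 | 2,2-dimethoxypropane | COC(C)(C)OC | starting material
10 | 15,16-O-isopropylidene-ent-labda-8(17),13-diene-3α,15,16-triol (side chain ends in a 2,2-dimethyl-4,7-dihydro-1,3-dioxepin-5-yl ring) | C=C1CC[C@H]2[C@@](C)(CC[C@@H](O)C2(C)C)[C@@H]1CCC1=CCOC(C)(C)OC1 | intermediate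
11 | diethylsilane | CC[SiH2]CC | starting material
12 | 3-O-(diethylsilyl) ether of 10 | C=C1CC[C@H]2[C@@](C)(CC[C@@H](O[SiH](CC)CC)C2(C)C)[C@@H]1CCC1=CCOC(C)(C)OC1 | intermediate
13 | oxasilolane of 10: SiEt2 bonded to O3 (α, equatorial) and to C18 (the equatorial 4β-CH2), 4α-CH3 kept | C=C1CC[C@H]2[C@@](C)(CC[C@@H](O[Si]3(CC)CC)[C@]2(C)C3)[C@@H]1CCC1=CCOC(C)(C)OC1 | intermediate
14 | angelic acid, (Z)-2-methylbut-2-enoic acid | C/C=C(/C)C(=O)O | starting material
15 | cyanuric fluoride | Fc1nc(F)nc(F)n1 | starting material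
16 | angeloyl fluoride, (Z)-2-methylbut-2-enoyl fluoride | C/C=C(/C)C(F)=O | intermediate
17 | hydrogen peroxide | OO | starting material
18 | 3α-angeloyloxy-18-[diethyl(fluoro)silyl]-15,16-O-isopropylidene-ent-labda-8(17),13-diene-15,16-diol | C=C1CC[C@H]2[C@@](C)(CC[C@@H](OC(=O)/C(C)=C\C)[C@]2(C)C[Si](F)(CC)CC)[C@@H]1CCC1=CCOC(C)(C)OC1 | intermediate
19 | 3-O-angeloyl-15,16-O-isopropylidene-ent-labda-8(17),13-diene-3α,15,16,18-tetraol | C=C1CC[C@H]2[C@@](C)(CC[C@@H](OC(=O)/C(C)=C\C)[C@]2(C)CO)[C@@H]1CCC1=CCOC(C)(C)OC1 | intermediate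
20 | ent-labda-8(17),13Z-diene-3α,15,16,18-tetraol 3-angelate, (3R,4S,5S,9R,10S) | C=C1CC[C@H]2[C@@](C)(CC[C@@H](OC(=O)/C(C)=C\C)[C@]2(C)CO)[C@@H]1CC/C(=C/CO)CO | target

## Step count and risks

Total step count: 8 (seven on the main line plus the one-step preparation of 16). Longest linear sequence: 7 steps (1 → 5 → 6 → 8 → 10 → 13 → 19 → 20).

The three steps most likely to fail are 7, 3 and 1.

**Step 7 (the proposed new reaction).** Three things can go wrong. The siliconate may be too hindered at O3 to acylate. Fluoride or alkoxide may act as a base on 16 and give a vinylketene, which leads to the deconjugated or E ester. The basic peroxide stage may start a 3 → 18 acyl shift. The fallback uses only known chemistry, sets out from 13 and comes back at 20. 13 is oxidised directly (30% H2O2, KF, KHCO3, THF/MeOH, 50 °C, Tamao–Fleming) to the 3α,18-diol acetonide F7. The primary hydroxyl is silylated (TBSCl, imidazole, DMF, 0 °C) to the 18-O-TBS ether F8. The hindered 3-OH is acylated with the mixed anhydride made from angelic acid 14 and 2,4,6-trichlorobenzoyl chloride (Et3N, toluene, 80 °C) to give the 3-O-angeloyl-18-O-TBS acetonide F9. Aqueous HF in MeCN then removes the silyl ether and the acetonide together to give 20.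

**Step 3.** Hydride displacement at the neopentyl C19 may be slow, or LiEt3BH may attack sulfur and return the 19-alcohol. The fallback replaces the intermolecular SN2 by an intramolecular etherification and a reductive ring opening; it sets out from 7 and comes back at 10. The reaction is stopped after the i-Bu2AlH stage and 7 is isolated. 7 is converted with 2,2-dimethoxypropane 9 and PPTS into the 15,16-O-isopropylidene 19-tosylate F5. KOt-Bu in THF at 0 °C closes the 3α,19-oxetane F6 by 4-exo-tet displacement, which is fast even at a neopentyl carbon. LiAlH4 in THF at 65 °C opens the oxetane at the primary carbon C19 and gives 10 directly.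

**Step 1.** The 14-OH may compete with the neopentyl 19-OH for TsCl, and a 14-sulfonate would eliminate. The fallback differentiates the hydroxyls by protecting groups instead of rate; it sets out from 1 and comes back at 8. 1 is peracetylated (Ac2O, pyridine, DMAP) to 3,14,19-tri-O-acetylandrographolide F1. NaBH4 as in step 2 gives 3,19-di-O-acetyl-14-deoxyandrographolide F2. K2CO3 in MeOH at 0 °C gives 14-deoxyandrographolide F3, whose only primary hydroxyl is O19. TsCl in pyridine gives 19-O-tosyl-14-deoxyandrographolide F4. F4 is taken through the conditions of step 3 (i-Bu2AlH, then LiEt3BH), passing through 7, to give 8.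

## Further compounds

F1 | step 1 | 3,14,19-tri-O-acetylandrographolide | C=C1CC[C@H]2[C@@](C)(CC[C@@H](OC(C)=O)[C@]2(COC(C)=O)C)[C@@H]1C/C=C1/C(=O)OC[C@H]1OC(C)=O
F2 | step 1 | 3,19-di-O-acetyl-14-deoxyandrographolide | C=C1CC[C@H]2[C@@](C)(CC[C@@H](OC(C)=O)[C@]2(COC(C)=O)C)[C@@H]1CCC1=CCOC1=O
F3 | step 1 | 14-deoxyandrographolide | C=C1CC[C@H]2[C@@](C)(CC[C@@H](O)[C@]2(CO)C)[C@@H]1CCC1=CCOC1=O
F4 | step 1 | 19-O-tosyl-14-deoxyandrographolide | C=C1CC[C@H]2[C@@](C)(CC[C@@H](O)[C@]2(COS(=O)(=O)c3ccc(C)cc3)C)[C@@H]1CCC1=CCOC1=O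
F5 | step 3 | 15,16-O-isopropylidene derivative of 7 (3α-OH, 19-OTs) | C=C1CC[C@H]2[C@@](C)(CC[C@@H](O)[C@]2(COS(=O)(=O)c3ccc(C)cc3)C)[C@@H]1CCC1=CCOC(C)(C)OC1
F6 | step 3 | 3α,19-epoxy (oxetane) 15,16-O-isopropylidene-ent-labda-8(17),13-diene-15,16-diol | C=C1CC[C@H]2[C@@](C)(CC[C@@H](O3)[C@]2(C3)C)[C@@H]1CCC1=CCOC(C)(C)OC1
F7 | step 7 | 15,16-O-isopropylidene-ent-labda-8(17),13-diene-3α,15,16,18-tetraol | C=C1CC[C@H]2[C@@](C)(CC[C@@H](O)[C@]2(C)CO)[C@@H]1CCC1=CCOC(C)(C)OC1
F8 | step 7 | 18-O-TBS ether of F7 | C=C1CC[C@H]2[C@@](C)(CC[C@@H](O)[C@]2(C)CO[Si](C)(C)C(C)(C)C)[C@@H]1CCC1=CCOC(C)(C)OC1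
F9 | step 7 | 3-O-angeloyl-18-O-TBS ether of F7 | C=C1CC[C@H]2[C@@](C)(CC[C@@H](OC(=O)/C(C)=C\C)[C@]2(C)CO[Si](C)(C)C(C)(C)C)[C@@H]1CCC1=CCOC(C)(C)OC1
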